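A small charge of free catalyst, 50 µM against 10 mM of starting material, has to turn over 200 times to finish the job, so we ask whether it lives that long.

- east: starting material 10 mM; reagent 50.0 mM; free catalyst 50 µM; time 30 min
- north-east: starting material 10 mM; reagent 120 mM; free catalyst 50 µM; time 30 min

* which of these there is most of at the end, counted by the starting material in it, east (target / starting material / catalyst intermediate C / side product)
* which of these there is most of at the end, counted by the starting material in it, north-east (target / starting material / catalyst intermediate C / side product)
* amount of the one of these that there is most of at the end, in percent of the starting material charged, east
* amount of the one of these that there is most of at the end, in percent of the starting material charged, north-east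

    reagent + free catalyst ⇌ catalyst intermediate A (K1 = 60.4 /M, k1 = 360 /M/min)
    catalyst intermediate A → catalyst intermediate B (k2 = 13.8 /min)
    starting material + catalyst intermediate B ⇌ catalyst intermediate C (K3 = 8140 /M, k3 = 1420 /M/min)
    catalyst intermediate C ⇌ catalyst intermediate D (K4 = 0.931, k4 = 16.4 /min)
    catalyst intermediate D → free catalyst + target (k5 = 16.5 /min)
    starting material + target → side product (k6 = 3.46 /M/min)
    reagent + catalyst intermediate C → spent catalyst (k7 = 3.37 /M/min)

In the round, free catalyst takes up reagent to give catalyst intermediate A, which becomes catalyst intermediate B. Catalyst intermediate B binds starting material to give catalyst intermediate C, which interconverts with catalyst intermediate D, and catalyst intermediate D releases target and free catalyst. There are two leaks: reagent attacks catalyst intermediate C to give spent catalyst, and starting material attacks target to give side product.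

We start with speed. Counting returns from catalyst intermediate D, each round spends a time tC = 0.126 min in catalyst intermediate C. Adding the average waits at each stop, tC among them, gives a round time T of 0.411 min in east, which would allow 73.0 rounds in 30 min.

But catalyst dies. In east, catalyst intermediate C moves on far faster than reagent kills it, yet it is exposed on every round, for the time tC. The risk per round is therefore 3.37 /M/min times reagent times tC. Its inverse is the turnover number N, the rounds a catalyst survives on average: 47.1 in east, fewer than the rounds needed. The gross target ceiling G = N times catalyst over starting material is 23.5 %. That costs far less reagent than the charge, so we hold reagent constant, a pseudo-first-order death.

Does the ceiling arrive in time? The catalyst lifetime τ = NT is 19.3 min, so for 30 min we reckon 18.6 % gross target in the east flask.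

Target in east is also eaten, though, with a half-life shorter than the run. Its loss constant is 0.0346 /min with starting material held at charge, which leaves 10.1 % target standing in east. Each target eaten costs a second starting material, so 73.0 % of the starting material remains, and starting material leads.

North-east has 120 mM of reagent, so N = 19.6, G = 9.81 %, T = 0.364 min and τ = 7.14 min. That gives 9.66 % gross and 4.42 % standing, so 85.1 % remains, and again starting material leads.

The forecast names starting material for east at 76 % and starting material for north-east at 85 %, holding that “more reagent kills the catalyst faster”. Its east figure is above ours.

The simulation gives starting material ahead in east at 74.0 %, against 14.3 % side product and 11.2 % target. In north-east it gives starting material at 85.0 %, against 9.60 % side product and 4.87 % target.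

Take a neighbouring flask, north-east with 25 mM of starting material. Reagent and catalyst are unchanged, and neither tC nor the risk per round contains starting material, so N stays 19.6. The ceiling stays 0.981 mM of gross target, now 3.92 % of this larger charge. At 30.0 min the neighbour holds 99.0 % of its catalyst as spent catalyst, with 0.646 % target and 6.51 % side product. At two starting materials per side product, that is 3.90 % gross target, and 92.6 % of its starting material remains.

Its constants come from no measurement; the run is a simulation.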